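**Plan**

- Numbering: C7 is the acetoxy carbon on the veratryl ring, C8 and C8' are the two methyl-bearing carbons, C7' is the benzylic CH2 on the guaiacyl ring, C9 and C9' are the methyl carbons.
- Feature used: C9 and C9' are syn on the C8–C8' bond of the zigzag chain, which is what a trans-3,4-disubstituted thiolane (ring atoms S, C9, C8, C8', C9'; sulfur bridging C9 and C9') leaves behind once both C–S bonds are hydrogenolysed.
- Retrosynthesis: remove the acetate and silyl groups; cut C7'–aryl (alkyl iodide plus guaiacyl Grignard reagent); re-link C9 and C9' through sulfur; cut C8–C9 and C8'–C9' ([3+2] of CH2=S(+)–CH2(−) with an E-alkene); cut the N-acyl bond to the sultam and the aryl–C7 bond (Friedel–Crafts with maleic anhydride).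
- Forward: veratrole + maleic anhydride → E-aroylacrylic acid → N-enoyl sultam → thiolane (the only ring formed, step 3) → C7 carbinol → silyl ether → C7' alcohol → iodide → aryl coupling → ring opened with Raney nickel (Ni) → desilylation, acetylation, phenol release.
- Stereochemistry: C8/C8' trans from the E-alkene in a suprafacial cycloaddition, absolute sense from the (2S)-bornane-10,2-sultam; C7 from a reagent-controlled (S)-CBS reduction; no stereocentre is touched afterwards.

Key step: step 3

Assumption: nonchelated dipolar cycloadditions to N-enoyl bornane-10,2-sultams are taken to follow the usual model (carbonyl anti to the N–S bond, s-cis enoyl unit, approach away from the pseudo-axial sulfonyl oxygen), under which the (2S)-auxiliary exposes the si face of the α-carbon, the face C8' requires; this pairing rests on analogy and is not proven for this dipole, and if the sense proved opposite the (2R)-auxiliary would be used with no other change.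

**Route**

Step 1
Reactants: 1 veratrole (1,2-dimethoxybenzene); 2 maleic anhydride
Product: 3 (E)-4-(3,4-dimethoxyphenyl)-4-oxobut-2-enoic acid
Conditions: AlCl3 (2.2 equiv), CH2Cl2, 0 °C → rt; aq. HCl
Reagents that add atoms: none
Why: Friedel–Crafts acylation of the electron-rich arene by the AlCl3-activated anhydride occurs para to a methoxy group and opens the anhydride to the keto acid, whose E alkene is the thermodynamic isomer under the acidic conditions.

Step 2
Reactants: 3 (E)-4-(3,4-dimethoxyphenyl)-4-oxobut-2-enoic acid; 4 (2S)-bornane-10,2-sultam [(1R)-(+)-2,10-camphorsultam]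
Product: 7 N-[(E)-4-(3,4-dimethoxyphenyl)-4-oxobut-2-enoyl]-(2S)-bornane-10,2-sultam, via aroylacryloyl chloride 5 (not isolated), via sodium sultamide 6 (not isolated)
Conditions: (COCl)2, DMF (cat.), CH2Cl2, 0 °C → rt, evaporate; separately 4, NaH, toluene, rt; crude 5 added at −20 °C → rt
Reagents that add atoms: none
Why: N-acylation of a sultam anion by an acid chloride is the standard way to N-enoyl sultams, the E geometry of 3 prevents collapse to a cyclic pseudo-chloride, and adding the chloride cold to a slight deficit of the anion keeps the sulfonamide from adding to the enone in conjugate fashion.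

Step 3
Reactants: 7 N-[(E)-4-(3,4-dimethoxyphenyl)-4-oxobut-2-enoyl]-(2S)-bornane-10,2-sultam; 8 chloromethyl trimethylsilylmethyl sulfide
Product: 10 N-[(3S,4S)-4-(3,4-dimethoxybenzoyl)thiolane-3-carbonyl]-(2S)-bornane-10,2-sultam, via thiocarbonyl ylide 9 (not isolated)
Conditions: CsF (4 equiv), 8 (3 equiv, slow addition), MeCN, rt
Reagents that add atoms: none
Why: Fluoride attack on silicon of 8 and 1,3-loss of chloride release the parent thiocarbonyl ylide 9, a nucleophilic 1,3-dipole that adds in a concerted suprafacial [3+2] cycloaddition (dipole HOMO, alkene LUMO) across the doubly acceptor-substituted alkene of 7, forming C8–C9 and C8'–C9' together. The closest known reaction type is the addition of this same ylide to chiral α,β-unsaturated N-acyl sultams, which gives trans-3,4-disubstituted thiolanes. The thiolane ring is closed by this intermolecular five-membered cycloaddition mode, the C–S–C unit supplying three ring atoms and the alkene two, so no separate cyclisation is involved. The trans relation of C8 and C8' follows from the E geometry of 7, which a concerted addition transfers unchanged, and their absolute sense is set by the (2S)-sultam, whose nonchelated s-cis enoyl conformer is expected to leave the si face of C8' open (see the assumption). The step needs face selectivity, secured by the auxiliary with the minor diastereomer removed by crystallisation or chromatography, and chemoselectivity for C=C over the aryl ketone, secured by the much lower LUMO of an alkene flanked by two carbonyl groups; regiochemistry does not arise because the dipole is symmetrical.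

Step 4
Reactants: 10 N-[(3S,4S)-4-(3,4-dimethoxybenzoyl)thiolane-3-carbonyl]-(2S)-bornane-10,2-sultam
Product: 11 N-[(3S,4S)-4-[(R)-(3,4-dimethoxyphenyl)(hydroxy)methyl]thiolane-3-carbonyl]-(2S)-bornane-10,2-sultam
Conditions: (S)-2-methyl-CBS-oxazaborolidine (0.5 equiv), BH3·SMe2, THF, −20 °C; MeOH quench
Reagents that add atoms: none
Why: Corey–Bakshi–Shibata reduction, in which the (S)-oxazaborolidine–borane complex binds the aryl ketone with the veratryl group as the large substituent and delivers hydride to give the (R)-carbinol at C7 under reagent control while the far less electrophilic N-acyl sultam is left alone at this temperature.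

Step 5
Reactants: 11 N-[(3S,4S)-4-[(R)-(3,4-dimethoxyphenyl)(hydroxy)methyl]thiolane-3-carbonyl]-(2S)-bornane-10,2-sultam
Product: 12 N-[(3S,4S)-4-[(R)-(tert-butyldimethylsilyloxy)(3,4-dimethoxyphenyl)methyl]thiolane-3-carbonyl]-(2S)-bornane-10,2-sultam
Conditions: TBSOTf, 2,6-lutidine, CH2Cl2, −78 → 0 °C
Reagents that add atoms: tert-butyldimethylsilyl trifluoromethanesulfonate, CC(C)(C)[Si](C)(C)OS(=O)(=O)C(F)(F)F
Why: Silylation of a hindered secondary benzylic alcohol with a silyl triflate and a hindered pyridine base is routine and leaves the acyl sultam, the thioether and all three stereocentres untouched.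

Step 6
Reactants: 12 N-[(3S,4S)-4-[(R)-(tert-butyldimethylsilyloxy)(3,4-dimethoxyphenyl)methyl]thiolane-3-carbonyl]-(2S)-bornane-10,2-sultam
Product: 13 [(3S,4S)-4-[(R)-(tert-butyldimethylsilyloxy)(3,4-dimethoxyphenyl)methyl]thiolan-3-yl]methanol
Conditions: LiBH4, MeOH (1 equiv), THF, 0 °C → rt
Reagents that add atoms: none
Why: Reductive cleavage of the activated N-acyl sultam by borohydride gives the primary C7' alcohol and returns the auxiliary, hydride addition being faster than enolisation so that C8' is not epimerised and the silyl ether is unaffected.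

Step 7
Reactants: 13 [(3S,4S)-4-[(R)-(tert-butyldimethylsilyloxy)(3,4-dimethoxyphenyl)methyl]thiolan-3-yl]methanol
Product: 14 (3R,4S)-3-(iodomethyl)-4-[(R)-(tert-butyldimethylsilyloxy)(3,4-dimethoxyphenyl)methyl]thiolane
Conditions: PPh3, I2, imidazole, CH2Cl2, 0 °C → rt
Reagents that add atoms: iodine, II
Why: Appel-type iodination with PPh3, I2 and imidazole converts the primary alcohol into the iodide by SN2 displacement at the CH2 carbon, conditions that a thioether and a silyl ether tolerate.

Step 8
Reactants: 15 4-bromo-2-methoxyphenol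
Product: 16 (4-bromo-2-methoxyphenoxy)(tert-butyl)dimethylsilane
Conditions: TBSCl, imidazole, DMF, rt
Reagents that add atoms: tert-butyldimethylsilyl chloride, CC(C)(C)[Si](C)(C)Cl
Why: Imidazole-promoted silylation of the phenol masks its acidic proton so that the aryl bromide can be converted into a Grignard reagent.

Step 9
Reactants: 14 (3R,4S)-3-(iodomethyl)-4-[(R)-(tert-butyldimethylsilyloxy)(3,4-dimethoxyphenyl)methyl]thiolane; 16 (4-bromo-2-methoxyphenoxy)(tert-butyl)dimethylsilane
Product: 18 (3R,4S)-3-[4-(tert-butyldimethylsilyloxy)-3-methoxybenzyl]-4-[(R)-(tert-butyldimethylsilyloxy)(3,4-dimethoxyphenyl)methyl]thiolane, via arylmagnesium bromide 17 (not isolated)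
Conditions: 16, Mg, THF, reflux; then 14, Li2CuCl4 (5 mol %), THF, −20 °C → rt
Reagents that add atoms: none
Why: Copper-catalysed cross-coupling of an aryl Grignard reagent with a primary alkyl iodide (Kochi-type coupling) forms the C7'–aryl bond at a carbon that is not stereogenic, and the silyl ethers and the thioether are inert to the organomagnesium reagent.

Step 10
Reactants: 18 (3R,4S)-3-[4-(tert-butyldimethylsilyloxy)-3-methoxybenzyl]-4-[(R)-(tert-butyldimethylsilyloxy)(3,4-dimethoxyphenyl)methyl]thiolane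
Product: 19 tert-butyl{[(1R,2S,3R)-4-[4-(tert-butyldimethylsilyloxy)-3-methoxyphenyl]-1-(3,4-dimethoxyphenyl)-2,3-dimethylbutyl]oxy}dimethylsilane
Conditions: Raney nickel (Ni, W-2, excess), EtOH/THF, rt → 50 °C
Reagents that add atoms: none
Why: Raney nickel hydrogenolysis of both C–S bonds (reductive desulfurisation) turns C9 and C9' into methyl groups, and because the bonds broken are at CH2 carbons the centres C8 and C8' are not involved, while silyl-protected benzylic and phenolic oxygens should survive under these mild conditions.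

Step 11
Reactants: 19 tert-butyl{[(1R,2S,3R)-4-[4-(tert-butyldimethylsilyloxy)-3-methoxyphenyl]-1-(3,4-dimethoxyphenyl)-2,3-dimethylbutyl]oxy}dimethylsilane
Product: 20 (1R,2S,3R)-1-(3,4-dimethoxyphenyl)-4-(4-hydroxy-3-methoxyphenyl)-2,3-dimethylbutan-1-ol
Conditions: Bu4NF, AcOH (1:1, excess), THF, rt → 40 °C
Reagents that add atoms: none
Why: Fluoride-mediated desilylation removes the aryl and the alkyl silyl ether in one operation, the acetic acid buffer keeping the medium non-basic so that C7 is not at risk.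

Step 12
Reactants: 20 (1R,2S,3R)-1-(3,4-dimethoxyphenyl)-4-(4-hydroxy-3-methoxyphenyl)-2,3-dimethylbutan-1-ol
Product: 21 (1R,2S,3R)-4-(4-acetoxy-3-methoxyphenyl)-1-(3,4-dimethoxyphenyl)-2,3-dimethylbutyl acetate
Conditions: Ac2O, pyridine, DMAP (cat.), CH2Cl2, rt
Reagents that add atoms: acetic anhydride, CC(=O)OC(C)=O
Why: DMAP-catalysed acylation with acetic anhydride esterifies both the phenol and the hindered secondary benzylic alcohol with retention at C7.

Step 13
Reactants: 21 (1R,2S,3R)-4-(4-acetoxy-3-methoxyphenyl)-1-(3,4-dimethoxyphenyl)-2,3-dimethylbutyl acetate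
Product: 22 (1R,2S,3R)-1-(3,4-dimethoxyphenyl)-4-(4-hydroxy-3-methoxyphenyl)-2,3-dimethylbutyl acetate (CNP0118842.1)
Conditions: pyrrolidine (1.5 equiv), CH2Cl2, 0 °C → rt
Reagents that add atoms: none
Why: Chemoselective aminolysis, since the aryl acetate with its far better phenoxide leaving group is cleaved by the secondary amine at a rate the hindered secondary alkyl acetate at C7 cannot match.

**Compound list**

1 | veratrole | COc1ccccc1OC | starting material
2 | maleic anhydride | O=C1OC(=O)C=C1 | starting material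
3 | (E)-4-(3,4-dimethoxyphenyl)-4-oxobut-2-enoic acid | OC(=O)/C=C/C(=O)c1ccc(OC)c(OC)c1 | intermediate
4 | (2S)-bornane-10,2-sultam [(1R)-(+)-2,10-camphorsultam] | CC1(C)[C@H]2CC[C@@]13CS(=O)(=O)N[C@H]3C2 | starting material
5 | (E)-4-(3,4-dimethoxyphenyl)-4-oxobut-2-enoyl chloride | ClC(=O)/C=C/C(=O)c1ccc(OC)c(OC)c1 | intermediate
6 | sodium salt of (2S)-bornane-10,2-sultam | CC1(C)[C@H]2CC[C@@]13CS(=O)(=O)[N-][C@H]3C2.[Na+] | intermediate
7 | N-[(E)-4-(3,4-dimethoxyphenyl)-4-oxobut-2-enoyl]-(2S)-bornane-10,2-sultam | CC1(C)[C@H]2CC[C@@]13CS(=O)(=O)N(C(=O)/C=C/C(=O)c4ccc(OC)c(OC)c4)[C@H]3C2 | intermediate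
8 | chloromethyl trimethylsilylmethyl sulfide | C[Si](C)(C)CSCCl | starting material
9 | thioformaldehyde S-methylide (parent thiocarbonyl ylide) | C=[S+][CH2-] | intermediate
10 | N-[(3S,4S)-4-(3,4-dimethoxybenzoyl)thiolane-3-carbonyl]-(2S)-bornane-10,2-sultam | CC1(C)[C@H]2CC[C@@]13CS(=O)(=O)N(C(=O)[C@H]4CSC[C@@H]4C(=O)c5ccc(OC)c(OC)c5)[C@H]3C2 | intermediate
11 | N-[(3S,4S)-4-[(R)-(3,4-dimethoxyphenyl)(hydroxy)methyl]thiolane-3-carbonyl]-(2S)-bornane-10,2-sultam | CC1(C)[C@H]2CC[C@@]13CS(=O)(=O)N(C(=O)[C@H]4CSC[C@@H]4[C@@H](O)c5ccc(OC)c(OC)c5)[C@H]3C2 | intermediate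
12 | N-[(3S,4S)-4-[(R)-(tert-butyldimethylsilyloxy)(3,4-dimethoxyphenyl)methyl]thiolane-3-carbonyl]-(2S)-bornane-10,2-sultam | CC1(C)[C@H]2CC[C@@]13CS(=O)(=O)N(C(=O)[C@H]4CSC[C@@H]4[C@@H](O[Si](C)(C)C(C)(C)C)c5ccc(OC)c(OC)c5)[C@H]3C2 | intermediate
13 | [(3S,4S)-4-[(R)-(tert-butyldimethylsilyloxy)(3,4-dimethoxyphenyl)methyl]thiolan-3-yl]methanol | OC[C@H]1CSC[C@@H]1[C@@H](O[Si](C)(C)C(C)(C)C)c1ccc(OC)c(OC)c1 | intermediate
14 | (3R,4S)-3-(iodomethyl)-4-[(R)-(tert-butyldimethylsilyloxy)(3,4-dimethoxyphenyl)methyl]thiolane | IC[C@H]1CSC[C@@H]1[C@@H](O[Si](C)(C)C(C)(C)C)c1ccc(OC)c(OC)c1 | intermediate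
15 | 4-bromo-2-methoxyphenol | COc1cc(Br)ccc1O | starting material
16 | (4-bromo-2-methoxyphenoxy)(tert-butyl)dimethylsilane | COc1cc(Br)ccc1O[Si](C)(C)C(C)(C)C | intermediate
17 | [4-(tert-butyldimethylsilyloxy)-3-methoxyphenyl]magnesium bromide | COc1cc([Mg]Br)ccc1O[Si](C)(C)C(C)(C)C | intermediate
18 | (3R,4S)-3-[4-(tert-butyldimethylsilyloxy)-3-methoxybenzyl]-4-[(R)-(tert-butyldimethylsilyloxy)(3,4-dimethoxyphenyl)methyl]thiolane | COc1cc(C[C@H]2CSC[C@@H]2[C@@H](O[Si](C)(C)C(C)(C)C)c2ccc(OC)c(OC)c2)ccc1O[Si](C)(C)C(C)(C)C | intermediate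
19 | tert-butyl{[(1R,2S,3R)-4-[4-(tert-butyldimethylsilyloxy)-3-methoxyphenyl]-1-(3,4-dimethoxyphenyl)-2,3-dimethylbutyl]oxy}dimethylsilane | COc1cc(C[C@@H](C)[C@H](C)[C@@H](O[Si](C)(C)C(C)(C)C)c2ccc(OC)c(OC)c2)ccc1O[Si](C)(C)C(C)(C)C | intermediate
20 | (1R,2S,3R)-1-(3,4-dimethoxyphenyl)-4-(4-hydroxy-3-methoxyphenyl)-2,3-dimethylbutan-1-ol | COc1cc(C[C@@H](C)[C@H](C)[C@@H](O)c2ccc(OC)c(OC)c2)ccc1O | intermediate
21 | (1R,2S,3R)-4-(4-acetoxy-3-methoxyphenyl)-1-(3,4-dimethoxyphenyl)-2,3-dimethylbutyl acetate | COc1cc(C[C@@H](C)[C@H](C)[C@@H](OC(C)=O)c2ccc(OC)c(OC)c2)ccc1OC(C)=O | intermediate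
22 | (1R,2S,3R)-1-(3,4-dimethoxyphenyl)-4-(4-hydroxy-3-methoxyphenyl)-2,3-dimethylbutyl acetate | COc1cc(C[C@@H](C)[C@H](C)[C@@H](OC(C)=O)c2ccc(OC)c(OC)c2)ccc1O | target

**Count and risks**

Total step count: 13. Longest linear sequence: 12 (steps 1–7 and 9–13 from veratrole; step 8 is a one-step branch).

Steps most likely to fail:

1. Step 3. Face discrimination by the auxiliary may be modest with so small and reactive a dipole, and the ylide may be consumed by oligomerisation before it meets the alkene. Fallback (control by separation instead of induction, same cycloaddition): setting out from acid 3, methylation (MeI, KHCO3, DMF) gives methyl (E)-4-(3,4-dimethoxyphenyl)-4-oxobut-2-enoate F1. The same ylide cycloaddition (8, CsF, MeCN) gives racemic methyl trans-4-(3,4-dimethoxybenzoyl)thiolane-3-carboxylate F2. LiOH in aqueous THF gives racemic trans-4-(3,4-dimethoxybenzoyl)thiolane-3-carboxylic acid F3; the trans isomer is the thermodynamic one, so base does not endanger it. (COCl)2 gives racemic trans-4-(3,4-dimethoxybenzoyl)thiolane-3-carbonyl chloride F4, which acylates sodium sultamide 6 to a pair of diastereomers, 10 and N-[(3R,4R)-4-(3,4-dimethoxybenzoyl)thiolane-3-carbonyl]-(2S)-bornane-10,2-sultam F5. These are separated by crystallisation or chromatography and the route is rejoined at 10.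

2. Step 4. The sense imposed by the catalyst at C7 is opposite to the Felkin–Anh preference expected from C8, so the pairing may be mismatched and selectivity may erode; coordination of borane to the ring sulfur may add an uncatalysed background reduction. Fallback (substrate control followed by inversion): setting out from 10, LiBH(s-Bu)3 in THF at −78 °C should give the Felkin–Anh carbinol N-[(3S,4S)-4-[(S)-(3,4-dimethoxyphenyl)(hydroxy)methyl]thiolane-3-carbonyl]-(2S)-bornane-10,2-sultam F6. Mitsunobu esterification (PPh3, diisopropyl azodicarboxylate, 4-nitrobenzoic acid, toluene, 0 °C) inverts C7 and gives (R)-(3,4-dimethoxyphenyl)[(3S,4S)-4-{[(2S)-bornane-10,2-sultam-N-yl]carbonyl}thiolan-3-yl]methyl 4-nitrobenzoate F7. LiBH4 cleaves both the ester and the acyl sultam to give (R)-(3,4-dimethoxyphenyl)[(3S,4S)-4-(hydroxymethyl)thiolan-3-yl]methanol F8. PPh3/I2/imidazole at 0 °C converts only the primary hydroxyl and gives (R)-(3,4-dimethoxyphenyl)[(3S,4R)-4-(iodomethyl)thiolan-3-yl]methanol F9. Silylation (TBSOTf, 2,6-lutidine) then gives iodide 14, where the route is rejoined.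

3. Step 9. Substitution at the β-branched primary iodide may be slow, so that halogen–magnesium exchange, reduction of the iodide or homocoupling of the Grignard reagent competes. Fallback (polarity of the alkyl partner reversed): setting out from 14, zinc insertion (Zn dust, LiCl, THF, 40 °C) gives {[(3R,4S)-4-[(R)-(tert-butyldimethylsilyloxy)(3,4-dimethoxyphenyl)methyl]thiolan-3-yl]methyl}zinc iodide F10, which undergoes Negishi coupling with aryl bromide 16 (Pd(OAc)2, SPhos, THF, 50 °C) to give 18, where the route is rejoined.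

Further compounds
F1 | step 3 | methyl (E)-4-(3,4-dimethoxyphenyl)-4-oxobut-2-enoate | COC(=O)/C=C/C(=O)c1ccc(OC)c(OC)c1
F2 | step 3 | methyl trans-4-(3,4-dimethoxybenzoyl)thiolane-3-carboxylate (racemic; 3S,4S enantiomer drawn) | COC(=O)[C@H]1CSC[C@@H]1C(=O)c1ccc(OC)c(OC)c1
F3 | step 3 | trans-4-(3,4-dimethoxybenzoyl)thiolane-3-carboxylic acid (racemic; 3S,4S enantiomer drawn) | OC(=O)[C@H]1CSC[C@@H]1C(=O)c1ccc(OC)c(OC)c1
F4 | step 3 | trans-4-(3,4-dimethoxybenzoyl)thiolane-3-carbonyl chloride (racemic; 3R,4S enantiomer drawn) | ClC(=O)[C@H]1CSC[C@@H]1C(=O)c1ccc(OC)c(OC)c1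
F5 | step 3 | N-[(3R,4R)-4-(3,4-dimethoxybenzoyl)thiolane-3-carbonyl]-(2S)-bornane-10,2-sultam | CC1(C)[C@H]2CC[C@@]13CS(=O)(=O)N(C(=O)[C@@H]4CSC[C@H]4C(=O)c5ccc(OC)c(OC)c5)[C@H]3C2
F6 | step 4 | N-[(3S,4S)-4-[(S)-(3,4-dimethoxyphenyl)(hydroxy)methyl]thiolane-3-carbonyl]-(2S)-bornane-10,2-sultam | CC1(C)[C@H]2CC[C@@]13CS(=O)(=O)N(C(=O)[C@H]4CSC[C@@H]4[C@H](O)c5ccc(OC)c(OC)c5)[C@H]3C2
F7 | step 4 | (R)-(3,4-dimethoxyphenyl)[(3S,4S)-4-{[(2S)-bornane-10,2-sultam-N-yl]carbonyl}thiolan-3-yl]methyl 4-nitrobenzoate | CC1(C)[C@H]2CC[C@@]13CS(=O)(=O)N(C(=O)[C@H]4CSC[C@@H]4[C@@H](OC(=O)c5ccc(cc5)[N+](=O)[O-])c6ccc(OC)c(OC)c6)[C@H]3C2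
F8 | step 4 | (R)-(3,4-dimethoxyphenyl)[(3S,4S)-4-(hydroxymethyl)thiolan-3-yl]methanol | OC[C@H]1CSC[C@@H]1[C@@H](O)c1ccc(OC)c(OC)c1
F9 | step 4 | (R)-(3,4-dimethoxyphenyl)[(3S,4R)-4-(iodomethyl)thiolan-3-yl]methanol | IC[C@H]1CSC[C@@H]1[C@@H](O)c1ccc(OC)c(OC)c1
F10 | step 9 | {[(3R,4S)-4-[(R)-(tert-butyldimethylsilyloxy)(3,4-dimethoxyphenyl)methyl]thiolan-3-yl]methyl}zinc iodide | I[Zn]C[C@H]1CSC[C@@H]1[C@@H](O[Si](C)(C)C(C)(C)C)c1ccc(OC)c(OC)c1
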